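**Strategy**

The oxolan-2-one ring is cut at C4–C5 and C2–C3: its C3(H)(CH3)–C4H2 edge is a propene unit lying between the lactone carbonyl and the ring carbinol carbon. The key step inserts that unit, as the titanacyclopropane made from n-PrMgBr and Ti(OiPr)4, between the nitrile carbon of a chiral-pool β-hydroxy nitrile (future C5, carrying the complete protected diol side chain) and CO2 (future C2), giving a γ-keto acid in one operation. The free tertiary hydroxyl then directs an anti-selective ketone reduction with lactonisation, C3 is corrected by kinetic protonation, and daphnetin is attached last through its more acidic 7-OH.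

Key step: step 3

Remark: lactone atoms are numbered O1, C2 (carbonyl), C3 (methyl-bearing), C4, C5; the target is read as (3R,5R) in the ring, with the two ring substituents cis, and (2S,3S) in the butyl chain.

**Route**

Step 1
Reactants: 1 methyl (4S)-2,2-dimethyl-1,3-dioxolane-4-carboxylate; 2 N,O-dimethylhydroxylamine hydrochloride
Product: 4 1-[(4S)-2,2-dimethyl-1,3-dioxolan-4-yl]ethan-1-one, via Weinreb amide 3 (not isolated)
Conditions: i-PrMgCl, THF, −20 °C; then MeMgBr, 0 °C; aq. NH4Cl
Reagents that add atoms: methylmagnesium bromide, C[Mg]Br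
Why: One-pot Weinreb ketone synthesis, in which the magnesium amide of 2 converts the ester into the Weinreb amide and the chelated adduct with MeMgBr should stop at the methyl ketone; the α-alkoxy stereocentre is not touched under these non-enolising conditions.

Step 2
Reactants: 4 1-[(4S)-2,2-dimethyl-1,3-dioxolan-4-yl]ethan-1-one; 5 acetonitrile
Product: 7 (3S)-3-[(4S)-2,2-dimethyl-1,3-dioxolan-4-yl]-3-hydroxybutanenitrile, via (cyanomethyl)lithium 6 (not isolated)
Conditions: MeCN, LiN(iPr)2, THF, −78 °C; then 4 precomplexed with MgBr2·OEt2 in CH2Cl2, −78 °C; aq. NH4Cl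
Reagents that add atoms: none
Why: 1,2-Addition of the acetonitrile anion under Cram chelate control, in which magnesium bridges the carbonyl oxygen and the adjacent dioxolane oxygen so that the nucleophile should enter from the face opposite the ring CH2 and set the tertiary carbinol as (3S), syn to the neighbouring C–O bond.

Step 3
Reactants: 7 (3S)-3-[(4S)-2,2-dimethyl-1,3-dioxolan-4-yl]-3-hydroxybutanenitrile; 8 n-propylmagnesium bromide; 9 carbon dioxide
Product: 13 (2RS,6S)-6-[(4S)-2,2-dimethyl-1,3-dioxolan-4-yl]-6-hydroxy-2-methyl-4-oxoheptanoic acid, via titanacyclopropane 10 (not isolated), via azatitanacyclopentene 11 (not isolated), via titanium carboxylate 12 (not isolated)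
Conditions: n-PrMgBr (1.0 equiv), Et2O, 0 °C; Ti(OiPr)4 (1.1 equiv), then n-PrMgBr (2.1 equiv), −78 °C → rt; CO2 (1 atm), 0 °C → rt; cold 1 M HCl
Reagents that add atoms: water, O
Why: Proposed new method: after the hydroxyl is masked as its magnesium alkoxide, Ti(OiPr)4 and two further equivalents of n-PrMgBr give dipropyltitanium diisopropoxide, which loses propane by β-hydride abstraction to titanacyclopropane 10, a propene 1,2-dianion equivalent; the nitrile inserts into its unsubstituted Ti–CH2 bond to give azatitanacyclopentene 11 (bond from the propene CH2 to the future C5), CO2 then inserts into the remaining Ti–CH(CH3) bond to give carboxylate 12 (bond from the methyl-bearing carbon to the future C2), and acid hydrolyses the ketimine to the ketone. The closest known reaction types are the Kulinkovich–Szymoniak coupling of nitriles with titanacyclopropanes, which without a Lewis acid stops at the azatitanacycle and can take up a second nitrile to give 1,4-diketones, and the carboxylation of titanium–carbon bonds of titanacycles with CO2; the sequence is a formal hetero-Pauson–Khand-type [2+2+1] union in which a nitrile and CO2 stand in for carbonyl and CO. No ring of the target closes here: the only ring formed is the transient five-membered azatitanacycle, closed by migratory insertion and opened on work-up. The new stereocentre at the methyl-bearing carbon arises without control, since nothing near the Ti–C bond biases it, and is set in step 5. The step needs regioselectivity (nitrile carbon to CH2, CO2 to CH(CH3)), which the steric preference for insertion into the less substituted Ti–C bond should secure because only the secondary Ti–C bond is then left for CO2, and chemoselectivity, which rests on the absence of a Lewis acid (no contraction to a cyclopropylamine), on one nitrile per titanium at low temperature (no second insertion) and on the inertness of the acetonide and the alkoxide.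

Step 4
Reactants: 13 (2RS,6S)-6-[(4S)-2,2-dimethyl-1,3-dioxolan-4-yl]-6-hydroxy-2-methyl-4-oxoheptanoic acid
Product: 15 (5R)-5-{(2S)-2-[(4S)-2,2-dimethyl-1,3-dioxolan-4-yl]-2-hydroxypropyl}-3-methyloxolan-2-one (both C3 epimers), via hydroxy acid 14 (not isolated)
Conditions: Me4NBH(OAc)3, MeCN–AcOH (1:1), −30 °C; then pyridinium 4-toluenesulfonate (cat.), CH2Cl2, rt
Reagents that add atoms: none
Why: Evans–Saksena hydroxyl-directed reduction, in which the tertiary hydroxyl exchanges onto boron and delivers hydride through a chair with the dioxolanyl group equatorial and the ketone side chain away from the axial methyl and acetate, so that the 1,3-anti diol, that is the (4R) carbinol, should form and close to the five-membered lactone (5-exo-trig lactonisation).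

Step 5
Reactants: 15 (5R)-5-{(2S)-2-[(4S)-2,2-dimethyl-1,3-dioxolan-4-yl]-2-hydroxypropyl}-3-methyloxolan-2-one (both C3 epimers)
Product: 16 (3R,5R)-5-{(2S)-2-[(4S)-2,2-dimethyl-1,3-dioxolan-4-yl]-2-hydroxypropyl}-3-methyloxolan-2-one
Conditions: LiN(iPr)2 (2.2 equiv), THF, −78 °C; then 2,6-di-tert-butyl-4-methylphenol, −78 °C; aq. NH4Cl
Reagents that add atoms: none
Why: Kinetic protonation of the lactone enolate (the hydroxyl carried as its lithium alkoxide), in which the bulky phenol should deliver the proton to the face opposite the C5 side chain, placing the methyl group cis to it and setting C3 as (R); the cis isomer is also the more stable one.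

Step 6
Reactants: 16 (3R,5R)-5-{(2S)-2-[(4S)-2,2-dimethyl-1,3-dioxolan-4-yl]-2-hydroxypropyl}-3-methyloxolan-2-one
Product: 17 (3R,5R)-3-methyl-5-[(2S,3S)-2,3,4-trihydroxy-2-methylbutyl]oxolan-2-one
Conditions: AcOH–H2O (4:1), 40 °C
Reagents that add atoms: none
Why: Acid-catalysed hydrolysis of the isopropylidene acetal, under which the lactone, the tertiary alcohol and all stereocentres should be stable.

Step 7
Reactants: 17 (3R,5R)-3-methyl-5-[(2S,3S)-2,3,4-trihydroxy-2-methylbutyl]oxolan-2-one
Product: 18 (2S,3S)-2,3-dihydroxy-3-methyl-4-[(2R,4R)-4-methyl-5-oxooxolan-2-yl]butyl 4-methylbenzenesulfonate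
Conditions: TsCl (1.05 equiv), Bu2SnO (2 mol %), Et3N, CH2Cl2, 0 °C → rt
Reagents that add atoms: 4-toluenesulfonyl chloride, Cc1ccc(cc1)S(Cl)(=O)=O
Why: Tin-acetal-catalysed regioselective sulfonylation, in which the stannylene formed across the terminal 1,2-diol activates the primary oxygen so that only the primary hydroxyl should be tosylated.

Step 8
Reactants: 18 (2S,3S)-2,3-dihydroxy-3-methyl-4-[(2R,4R)-4-methyl-5-oxooxolan-2-yl]butyl 4-methylbenzenesulfonate; 19 daphnetin (7,8-dihydroxy-2H-chromen-2-one)
Product: 21 (3R,5R)-5-{(2S,3S)-2,3-dihydroxy-4-[(8-hydroxy-2-oxo-2H-chromen-7-yl)oxy]-2-methylbutyl}-3-methyloxolan-2-one, via epoxide 20 (not isolated)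
Conditions: 19 (1.5 equiv), K2CO3 (1.2 equiv), DMF, 50 °C, argon
Reagents that add atoms: none
Why: Williamson-type etherification through the terminal epoxide, in which base closes the tosyloxy alcohol to the oxirane (3-exo-tet, carbinol stereocentre untouched) and the 7-phenoxide of daphnetin, the more acidic phenol because it is conjugated with the pyranone carbonyl, should open it at the primary carbon, leaving 8-OH free.

**Compound list**

1 | methyl (4S)-2,2-dimethyl-1,3-dioxolane-4-carboxylate | COC(=O)[C@@H]1COC(C)(C)O1 | starting material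
2 | N,O-dimethylhydroxylamine hydrochloride | CNOC.Cl | starting material
3 | (4S)-N-methoxy-N,2,2-trimethyl-1,3-dioxolane-4-carboxamide (Weinreb amide) | CON(C)C(=O)[C@@H]1COC(C)(C)O1 | intermediate
4 | 1-[(4S)-2,2-dimethyl-1,3-dioxolan-4-yl]ethan-1-one | CC(=O)[C@@H]1COC(C)(C)O1 | intermediate
5 | acetonitrile | CC#N | starting material
6 | (cyanomethyl)lithium | [Li]CC#N | intermediate
7 | (3S)-3-[(4S)-2,2-dimethyl-1,3-dioxolan-4-yl]-3-hydroxybutanenitrile | N#CC[C@](C)(O)[C@@H]1COC(C)(C)O1 | intermediate
8 | n-propylmagnesium bromide | CCC[Mg]Br | starting material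
9 | carbon dioxide | O=C=O | starting material
10 | diisopropoxy(η2-propene)titanium (2-methyltitanacyclopropane) | CC1C[Ti]1(OC(C)C)OC(C)C | intermediate
11 | azatitanacyclopentene from 7 (bromomagnesium alkoxide) and 10 | CC(C)O[Ti]1(OC(C)C)N=C(C[C@](C)(O[Mg]Br)[C@@H]2COC(C)(C)O2)CC1C | intermediate
12 | titanium carboxylate from 11 and CO2 | CC(C)O[Ti]1(OC(C)C)N=C(C[C@](C)(O[Mg]Br)[C@@H]2COC(C)(C)O2)CC(C)C(=O)O1 | intermediate
13 | (2RS,6S)-6-[(4S)-2,2-dimethyl-1,3-dioxolan-4-yl]-6-hydroxy-2-methyl-4-oxoheptanoic acid | CC(CC(=O)C[C@](C)(O)[C@@H]1COC(C)(C)O1)C(=O)O | intermediate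
14 | (2RS,4R,6S)-6-[(4S)-2,2-dimethyl-1,3-dioxolan-4-yl]-4,6-dihydroxy-2-methylheptanoic acid | CC(C[C@@H](O)C[C@](C)(O)[C@@H]1COC(C)(C)O1)C(=O)O | intermediate
15 | (5R)-5-{(2S)-2-[(4S)-2,2-dimethyl-1,3-dioxolan-4-yl]-2-hydroxypropyl}-3-methyloxolan-2-one, both C3 epimers | CC1C[C@H](C[C@](C)(O)[C@@H]2COC(C)(C)O2)OC1=O | intermediate
16 | (3R,5R)-5-{(2S)-2-[(4S)-2,2-dimethyl-1,3-dioxolan-4-yl]-2-hydroxypropyl}-3-methyloxolan-2-one | C[C@@H]1C[C@H](C[C@](C)(O)[C@@H]2COC(C)(C)O2)OC1=O | intermediate
17 | (3R,5R)-3-methyl-5-[(2S,3S)-2,3,4-trihydroxy-2-methylbutyl]oxolan-2-one | C[C@@H]1C[C@H](C[C@](C)(O)[C@@H](O)CO)OC1=O | intermediate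
18 | (2S,3S)-2,3-dihydroxy-3-methyl-4-[(2R,4R)-4-methyl-5-oxooxolan-2-yl]butyl 4-methylbenzenesulfonate | C[C@@H]1C[C@H](C[C@](C)(O)[C@@H](O)COS(=O)(=O)c2ccc(C)cc2)OC1=O | intermediate
19 | daphnetin (7,8-dihydroxy-2H-chromen-2-one) | Oc1ccc2ccc(=O)oc2c1O | starting material
20 | (3R,5R)-5-{(2S)-2-hydroxy-2-[(2S)-oxiran-2-yl]propyl}-3-methyloxolan-2-one | C[C@@H]1C[C@H](C[C@](C)(O)[C@@H]2CO2)OC1=O | intermediate
21 | (3R,5R)-5-{(2S,3S)-2,3-dihydroxy-4-[(8-hydroxy-2-oxo-2H-chromen-7-yl)oxy]-2-methylbutyl}-3-methyloxolan-2-one | C[C@@H]1C[C@H](C[C@](C)(O)[C@@H](O)COc2ccc3ccc(=O)oc3c2O)OC1=O | target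

**Count and risks**

Total steps: 8. Longest linear sequence: 8 steps (1 → 21).

Steps most likely to fail:

1. Step 3 (proposed new method). Protonolysis or a second nitrile insertion may outrun capture by CO2, CO2 may insert only sluggishly into the secondary Ti–C bond, or the nitrile may insert at the substituted carbon of the titanacyclopropane. Fallback with known chemistry, setting out from 7: addition of 2-methylallylmagnesium chloride (excess, THF, 0 °C; buffered aqueous hydrolysis of the ketimine) should give (6S)-6-[(4S)-2,2-dimethyl-1,3-dioxolan-4-yl]-6-hydroxy-2-methylhept-1-en-4-one F1. Evans–Saksena reduction as in step 4 should give (2S,4R)-2-[(4S)-2,2-dimethyl-1,3-dioxolan-4-yl]-6-methylhept-6-ene-2,4-diol F2. Hydroboration–oxidation (9-borabicyclo[3.3.1]nonane, THF; NaOH, H2O2) should give (4R,6S)-6-[(4S)-2,2-dimethyl-1,3-dioxolan-4-yl]-2-methylheptane-1,4,6-triol F3 as both C2 epimers. Oxidative lactonisation (2,2,6,6-tetramethylpiperidin-1-oxyl, PhI(OAc)2, CH2Cl2) comes back to the route at 15.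

2. Step 4. Facial discrimination may be poor because the directing carbinol is tertiary and the chair has to tell methyl from dioxolanyl. Fallback, setting out from 13: unselective reduction (NaBH4, MeOH–THF, 0 °C; acid) should give 15 together with its C5 epimer, (5S)-5-{(2S)-2-[(4S)-2,2-dimethyl-1,3-dioxolan-4-yl]-2-hydroxypropyl}-3-methyloxolan-2-one F4. After chromatographic separation, F4 is opened (LiOH, THF–H2O) to (2RS,4S,6S)-6-[(4S)-2,2-dimethyl-1,3-dioxolan-4-yl]-4,6-dihydroxy-2-methylheptanoic acid F5. Mitsunobu lactonisation (PPh3, diisopropyl azodicarboxylate, THF) should close it with inversion at the carbinol carbon, so that both epimers converge on 15.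

3. Step 8. Alkylation may also occur at 8-OH or at both phenolic oxygens, and opening of the epoxide by the phenoxide may be slow. Fallback, setting out from 18: alkylation of 7-hydroxy-2-oxo-2H-chromene-8-carbaldehyde, which has a single phenolic OH (K2CO3, DMF, 50 °C), should give 7-{[(2S,3S)-2,3-dihydroxy-3-methyl-4-[(2R,4R)-4-methyl-5-oxooxolan-2-yl]butyl]oxy}-2-oxo-2H-chromene-8-carbaldehyde F6. Baeyer–Villiger (Dakin-type) oxidation with 3-chloroperbenzoic acid (CH2Cl2, NaHCO3) should give 7-{[(2S,3S)-2,3-dihydroxy-3-methyl-4-[(2R,4R)-4-methyl-5-oxooxolan-2-yl]butyl]oxy}-2-oxo-2H-chromen-8-yl formate F7. Methanolysis (KHCO3, MeOH, 0 °C) frees the 8-OH and comes back to the route at 21.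

**Further compounds**

F1 | step 3 | (6S)-6-[(4S)-2,2-dimethyl-1,3-dioxolan-4-yl]-6-hydroxy-2-methylhept-1-en-4-one | CC(=C)CC(=O)C[C@](C)(O)[C@@H]1COC(C)(C)O1
F2 | step 3 | (2S,4R)-2-[(4S)-2,2-dimethyl-1,3-dioxolan-4-yl]-6-methylhept-6-ene-2,4-diol | CC(=C)C[C@H](C[C@](C)(O)[C@@H]1COC(C)(C)O1)O
F3 | step 3 | (2RS,4R,6S)-6-[(4S)-2,2-dimethyl-1,3-dioxolan-4-yl]-2-methylheptane-1,4,6-triol | OCC(C)C[C@H](C[C@](C)(O)[C@@H]1COC(C)(C)O1)O
F4 | step 4 | (3RS,5S)-5-{(2S)-2-[(4S)-2,2-dimethyl-1,3-dioxolan-4-yl]-2-hydroxypropyl}-3-methyloxolan-2-one | CC1C[C@@H](C[C@](C)(O)[C@@H]2COC(C)(C)O2)OC1=O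
F5 | step 4 | (2RS,4S,6S)-6-[(4S)-2,2-dimethyl-1,3-dioxolan-4-yl]-4,6-dihydroxy-2-methylheptanoic acid | CC(C[C@H](O)C[C@](C)(O)[C@@H]1COC(C)(C)O1)C(=O)O
F6 | step 8 | 7-{[(2S,3S)-2,3-dihydroxy-3-methyl-4-[(2R,4R)-4-methyl-5-oxooxolan-2-yl]butyl]oxy}-2-oxo-2H-chromene-8-carbaldehyde | C[C@@H]1C[C@H](C[C@](C)(O)[C@@H](O)COc2ccc3ccc(=O)oc3c2C=O)OC1=O
F7 | step 8 | 7-{[(2S,3S)-2,3-dihydroxy-3-methyl-4-[(2R,4R)-4-methyl-5-oxooxolan-2-yl]butyl]oxy}-2-oxo-2H-chromen-8-yl formate | C[C@@H]1C[C@H](C[C@](C)(O)[C@@H](O)COc2ccc3ccc(=O)oc3c2OC=O)OC1=O
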